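The readings stem from a simulated flask on assumed constants.

- Grey and ochre ran at the same temperature with the same charges of starting material and partner, but grey carried more free catalyst, 31 µM against 4.7 µM. Grey's target fell from 51.3 % at 12.0 h to 10.7 % at 30.0 h, while ochre's was still climbing at 43.3 %. I had to decide whether the next flasks should be left beyond 20 h.

| flask | starting material | partner | free catalyst | temperature | remark | time |
|---|---|---|---|---|---|---|
| ochre | 20 mM | 40 mM (fed, over 30 min) | 4.7 µM | 78 °C | run made earlier |  |
| blue | 20 mM | 40 mM (fed, over 30 min) | 12 µM | 116 °C | run made earlier |  |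
| grey | 20 mM | 40 mM (fed, over 30 min) | 31 µM | 78 °C | run made earlier |  |
| red | 20 mM | 43 mM (fed, over 30 min) | 10 µM | 116 °C | run made earlier |  |
| theta | 20 mM | 10.0 mM (fed, over 30 min) | 30 µM | 130 °C |  | 20 h |
| zeta | 20 mM | 40.0 mM (fed, over 30 min) | 10 µM | 100 °C |  | 20 h |
| epsilon | 20 mM | 150 mM (fed, over 100 min) | 10 µM | 100 °C |  | 20 h |
| delta | 20 mM | 40.0 mM (fed, over 20 min) | 6.0 µM | 100 °C |  | 20 h |
| eta | 20 mM | 40.0 mM (fed, over 50 min) | 5.0 µM | 60 °C |  | 20 h |

| run | time / h | target / % | starting material / % |
|---|---|---|---|
| ochre | 6.00 | 11.4 | 87.6 |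
| ochre | 12.0 | 22.8 | 77.2 |
| ochre | 20.0 | 32.7 | 64.5 |
| ochre | 25.0 | 38.5 | 58.5 |
| ochre | 30.0 | 43.3 | 51.6 |
| blue | 0.417 | 9.5 | 91.2 |
| blue | 0.667 | 15.9 | 83.5 |
| blue | 1.33 | 28.5 | 68.4 |
| blue | 2.50 | 40.6 | 53.8 |
| blue | 5.00 | 48.3 | 41.5 |
| grey | 6.00 | 49.5 | 41.4 |
| grey | 12.0 | 51.3 | 13.9 |
| grey | 20.0 | 28.8 | 1.9 |
| grey | 25.0 | 18.2 | 0.3 |
| grey | 30.0 | 10.7 | 0.6 |
| red | 0.833 | 18.1 | 80.8 |
| red | 2.00 | 33.0 | 63.7 |
| red | 2.50 | 35.9 | 59.2 |
| red | 4.00 | 43.8 | 49.5 |
| red | 5.00 | 45.3 | 46.5 |

(each reading ± 0.5 percentage points)

- all flasks from highest to lowest amount of target, in percent of the starting material charged, at 20 h (theta / zeta / epsilon / delta / eta)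
- the same order at 3.0 d (theta / zeta / epsilon / delta / eta)
- the amount of target, in percent of the starting material charged of the flask you put first, at 20 h
- the amount of target, in percent of the starting material charged of the flask you put last, at 20 h

- what was read earlier has a scatter of 0.5 percentage points, one standard deviation

- By 20.0 h hardly any starting material remained in grey, so I read its target as decaying alone, pseudo-first-order in target. Its mean half-life over the last 10.0 h was 7.00 h.
- Replacing the curve by that mean cost little: grey's two successive intervals gave 7.55 h and 6.52 h.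
- Temperature needed an assumption. Per unit of catalyst, the mean first-order loss of starting material read 5.02 times faster in blue, up to 1.33 h, than in grey, up to 6.00 h, and I let the loss of target speed up alike, geometrically in temperature.
- Scaling grey's half-life inversely with free catalyst and by that speed-up gave my carried quantity, the target half-life at 100 °C under 10 µM of free catalyst: 8.53 h. At a fixed temperature I took it to stretch in proportion as free catalyst falls.
- The wait from 20 h to 3.0 d is 6.10 such half-lives, so I decided that zeta and epsilon were not worth leaving beyond 20 h.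
- For theta the same scaling gave 0.795 h, shorter than its 20 h, so I expected theta last, provided its free catalyst survived.
- The forecast differed on theta. It gave delta > zeta > epsilon > theta > eta at 20 h, delta > eta > zeta > theta > epsilon at 3.0 d, 54 % for the leader and 13 % for the last, and of theta it said “Theta dies early and is partner-limited, near 20%”.
- The flasks gave epsilon > delta > zeta > eta > theta at 20 h and delta > eta > epsilon > zeta > theta at 3.0 d.

    starting material + free catalyst ⇌ catalyst intermediate A (K = 5.50 /M, k = 710 /M/min, Ea = 48.0 kJ/mol, ΔH = −2.00 kJ/mol)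
    partner + catalyst intermediate A → catalyst intermediate B (k = 5400 /M/min, Ea = 39.0 kJ/mol)
    catalyst intermediate B ⇌ by-product + catalyst intermediate C (K = 0.00690 M, k = 210 /min, Ea = 90.0 kJ/mol, ΔH = −56.0 kJ/mol)
    catalyst intermediate C → free catalyst + target (k = 16.0 /min, Ea = 83.0 kJ/mol)
    free catalyst + target → free catalyst + over-reaction product (k = 160 /M/min, Ea = 46.0 kJ/mol)
    catalyst intermediate B → spent catalyst (k = 0.00380 /min, Ea = 125 kJ/mol)
    (constants at 100 °C)

- Epsilon led with 57.6 %, and free catalyst then stood at 30.9 % of its charge. Taking that share as the mean over the wait stretches the half-life to 27.6 h, which carries epsilon's target to 15.6 % at 72.0 h; the flask held 16.3 %. Theta kept 36.7 % of its free catalyst, which puts its half-life at 2.17 h, shorter than 20 h, and at 20.0 h theta held 0.115 % of target.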